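The disconnection on which everything rests is the bond between ring carbon C5 of the oxolan-2-one (the O–CH) and the vinylic CH of the 3-acetoxy-2-methylpropenyl arm. C5 is at once an allylic carbinol carbon and the γ-carbon of a γ-hydroxy-α-methylene ester. A Nozaki–Hiyama–Kishi addition of (E)-3-iodo-2-methylallyl acetate to an open-chain aldehyde that already carries the acrylate, the methacrylate and both other stereocentres therefore forms this bond, sets the C5 configuration under Felkin–Anh control and closes the five-membered lactone ring in the same operation. The aldehyde comes from a catalytic asymmetric, syn-selective 2-(methoxycarbonyl)allylation of a β,γ-unsaturated aldehyde.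

Key step: step 13

Remark: in step 7 the chiral ligand is used as the enantiomer that directs the allyl group to the Si face of the aldehyde carbon of 7; its absolute descriptor is not restated.

Step 1
Reactants: 1 tert-butyl(but-3-yn-1-yloxy)dimethylsilane
Product: 4 (2E)-5-[(tert-butyldimethylsilyl)oxy]-3-methylpent-2-en-1-ol, via alkenylalane 2 (not isolated), via lithium alkenylalanate 3 (not isolated)
Conditions: Me3Al, Cp2ZrCl2 (cat.), CH2Cl2, 0 °C → rt; volatiles removed; n-BuLi, hexane/THF, −78 °C; (CH2O)n, THF, rt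
Reagents that add atoms: trimethylaluminium C[Al](C)C; paraformaldehyde (as formaldehyde) C=O
Why: Negishi zirconium-catalysed carboalumination adds methyl and aluminium syn across the terminal alkyne with methyl on the internal carbon, and hydroxymethylation of the alanate with formaldehyde goes with retention, which fixes the E trisubstituted alkene.

Step 2
Reactants: 4 (2E)-5-[(tert-butyldimethylsilyl)oxy]-3-methylpent-2-en-1-ol
Product: 5 (3E)-1-[(tert-butyldimethylsilyl)oxy]-5-[(tert-butyldiphenylsilyl)oxy]-3-methylpent-3-ene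
Conditions: TBDPSCl, imidazole, CH2Cl2, 0 °C → rt
Reagents that add atoms: tert-butyldiphenylsilyl chloride CC(C)(C)[Si](Cl)(c1ccccc1)c1ccccc1
Why: Silyl ether formation on a primary allylic alcohol is routine, and the acid-stable TBDPS group is chosen so that it outlasts both later TBS removals.

Step 3
Reactants: 5 (3E)-1-[(tert-butyldimethylsilyl)oxy]-5-[(tert-butyldiphenylsilyl)oxy]-3-methylpent-3-ene
Product: 6 (3E)-5-[(tert-butyldiphenylsilyl)oxy]-3-methylpent-3-en-1-ol
Conditions: CSA (cat.), MeOH/CH2Cl2, 0 °C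
Reagents that add atoms: none
Why: Acid-catalysed methanolysis (selective desilylation) cleaves a primary TBS ether much faster than a primary TBDPS ether.

Step 4
Reactants: 6 (3E)-5-[(tert-butyldiphenylsilyl)oxy]-3-methylpent-3-en-1-ol
Product: 7 (3E)-5-[(tert-butyldiphenylsilyl)oxy]-3-methylpent-3-enal
Conditions: Dess–Martin periodinane, NaHCO3, CH2Cl2, 0 °C; used crude
Reagents that add atoms: none
Why: Dess–Martin oxidation under buffered, non-basic conditions should give the β,γ-unsaturated aldehyde without moving the double bond into conjugation.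

Step 5
Reactants: 8 methyl acrylate; 9 [(tert-butyldimethylsilyl)oxy]acetaldehyde
Product: 10 methyl 4-[(tert-butyldimethylsilyl)oxy]-3-hydroxy-2-methylidenebutanoate (racemic)
Conditions: DABCO (0.5 equiv), neat (excess 8), rt
Reagents that add atoms: none
Why: Morita–Baylis–Hillman reaction with a reactive α-silyloxy aldehyde; the carbinol centre is racemic but is erased in step 6.

Step 6
Reactants: 10 methyl 4-[(tert-butyldimethylsilyl)oxy]-3-hydroxy-2-methylidenebutanoate
Product: 11 methyl (2Z)-2-(bromomethyl)-4-[(tert-butyldimethylsilyl)oxy]but-2-enoate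
Conditions: NBS, Me2S, CH2Cl2, 0 °C → rt
Reagents that add atoms: N-bromosuccinimide BrN1C(=O)CCC1=O
Why: Corey–Kim-type activation of the allylic alcohol followed by SN2′ attack of bromide should give the thermodynamically preferred (Z)-2-(bromomethyl)alk-2-enoate, in which CH2Br and CH2OTBS are cis.

Step 7
Reactants: 7 (3E)-5-[(tert-butyldiphenylsilyl)oxy]-3-methylpent-3-enal; 11 methyl (2Z)-2-(bromomethyl)-4-[(tert-butyldimethylsilyl)oxy]but-2-enoate
Product: 13 methyl (3S,4R,6E)-3-{[(tert-butyldimethylsilyl)oxy]methyl}-8-[(tert-butyldiphenylsilyl)oxy]-4-hydroxy-6-methyl-2-methylideneoct-6-enoate, via allylchromium(III) species 12 (not isolated)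
Conditions: CrCl2 (10 mol %), chiral carbazole-bis(oxazoline) ligand (12 mol %), i-Pr2NEt, Mn, Cp2ZrCl2, THF, rt; aq. NaHCO3 work-up
Reagents that add atoms: none
Why: Catalytic asymmetric Nozaki–Hiyama allylation (chromium-catalysed 2-(alkoxycarbonyl)allylation): allylchromium 12 reacts at its γ-carbon through a chair transition state in which the geometry with CH2Cr cis to CH2OTBS gives the syn adduct, the chiral ligand directs attack to the Si face of the aldehyde and so sets both centres, and Cp2ZrCl2 releases the alkoxide from chromium so that the hydroxy ester is obtained unlactonised.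

Step 8
Reactants: 13 methyl (3S,4R,6E)-3-{[(tert-butyldimethylsilyl)oxy]methyl}-8-[(tert-butyldiphenylsilyl)oxy]-4-hydroxy-6-methyl-2-methylideneoct-6-enoate
Product: 14 methyl (3S,4R,6E)-3-{[(tert-butyldimethylsilyl)oxy]methyl}-8-[(tert-butyldiphenylsilyl)oxy]-6-methyl-2-methylidene-4-[(2-methylprop-2-enoyl)oxy]oct-6-enoate
Conditions: methacrylic anhydride, Et3N, DMAP (cat.), CH2Cl2, 0 °C
Reagents that add atoms: methacrylic anhydride C=C(C)C(=O)OC(=O)C(C)=C
Why: DMAP-catalysed acylation (esterification) of the secondary alcohol should outrun its lactonisation onto the acrylate ester.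

Step 9
Reactants: 14 methyl (3S,4R,6E)-3-{[(tert-butyldimethylsilyl)oxy]methyl}-8-[(tert-butyldiphenylsilyl)oxy]-6-methyl-2-methylidene-4-[(2-methylprop-2-enoyl)oxy]oct-6-enoate
Product: 15 methyl (3S,4R,6E)-8-[(tert-butyldiphenylsilyl)oxy]-3-(hydroxymethyl)-6-methyl-2-methylidene-4-[(2-methylprop-2-enoyl)oxy]oct-6-enoate
Conditions: HF·pyridine, pyridine, THF, 0 °C
Reagents that add atoms: none
Why: Selective desilylation with buffered HF·pyridine removes the primary TBS ether while the primary TBDPS ether and the three esters stay, and the mild conditions should keep the methacrylate from shifting to the new primary hydroxyl.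

Step 10
Reactants: 15 methyl (3S,4R,6E)-8-[(tert-butyldiphenylsilyl)oxy]-3-(hydroxymethyl)-6-methyl-2-methylidene-4-[(2-methylprop-2-enoyl)oxy]oct-6-enoate
Product: 16 methyl (3R,4R,6E)-8-[(tert-butyldiphenylsilyl)oxy]-3-formyl-6-methyl-2-methylidene-4-[(2-methylprop-2-enoyl)oxy]oct-6-enoate
Conditions: Dess–Martin periodinane, NaHCO3, CH2Cl2, 0 °C; used at once
Reagents that add atoms: none
Why: Dess–Martin oxidation works without base, so the methylidene double bond should not move into conjugation, the α-centre should not epimerise and the β-methacrylate should not be eliminated.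

Step 11
Reactants: 17 prop-2-yn-1-ol
Product: 19 (2E)-3-iodo-2-methylprop-2-en-1-ol, via alkenylalane 18 (not isolated)
Conditions: Me3Al, Cp2ZrCl2 (cat.), CH2Cl2, 0 °C → rt; I2, THF, −30 → 0 °C
Reagents that add atoms: trimethylaluminium C[Al](C)C; iodine II
Why: Negishi carboalumination of the aluminium alkoxide of propargyl alcohol is syn and regioselective, and iodinolysis of the C–Al bond with retention gives the E iodide.

Step 12
Reactants: 19 (2E)-3-iodo-2-methylprop-2-en-1-ol
Product: 20 (2E)-3-iodo-2-methylprop-2-en-1-yl acetate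
Conditions: Ac2O, pyridine, DMAP (cat.), CH2Cl2, 0 °C → rt
Reagents that add atoms: acetic anhydride CC(=O)OC(C)=O
Why: Acetylation (esterification) of a primary allylic alcohol is routine and does not touch the alkenyl iodide.

Step 13
Reactants: 16 methyl (3R,4R,6E)-8-[(tert-butyldiphenylsilyl)oxy]-3-formyl-6-methyl-2-methylidene-4-[(2-methylprop-2-enoyl)oxy]oct-6-enoate; 20 (2E)-3-iodo-2-methylprop-2-en-1-yl acetate
Product: 23 (1R,3E)-1-[(2R,3R)-2-[(1E)-3-acetoxy-2-methylprop-1-en-1-yl]-4-methylidene-5-oxooxolan-3-yl]-5-[(tert-butyldiphenylsilyl)oxy]-3-methylpent-3-en-1-yl 2-methylprop-2-enoate, via alkenylchromium(III) reagent 21 (not isolated), via open hydroxy ester 22 (not isolated)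
Conditions: CrCl2 (6 equiv), NiCl2 (0.5 mol %), DMSO/THF, rt; aq. NH4Cl work-up; then PPTS (cat.), CH2Cl2, rt
Reagents that add atoms: none
Why: Nozaki–Hiyama–Kishi reaction: Ni(0) inserts into the C–I bond of 20 with retention of the E geometry and hands the alkenyl group to chromium, and the resulting alkenylchromium(III) 21 adds 1,2 to the aldehyde of 16 to give 22. The closest precedent is the Ni/Cr-mediated alkenylation of α-branched, base-sensitive aldehydes, chosen here because the reagent is non-basic and should leave the doubly activated α-hydrogen of 16, the β-methacrylate, the acrylate and the allylic acetate untouched (the nickel loading is kept low for the latter). The new carbinol centre is set by the two existing centres: in the Felkin–Anh transition state the branched acyloxyalkyl arm stands anti to the incoming alkenyl group with the flat acrylate unit inside, and the 1,3-anti preference of a β-acyloxy aldehyde points the same way, so that Re-face attack should give the (R)-carbinol. Mild acid then closes the only ring formed, the γ-lactone, by 5-exo-trig attack of the new hydroxyl on the acrylate ester carbon with loss of methanol, which places the alkenyl group and the side chain on the adjacent ring carbon trans. The step needs 1,2-addition to the aldehyde in preference to the two Michael acceptors, which the alkenylchromium reagent secures, and lactonisation in preference to a 1,3-shift of the methacrylate, which the irreversible five-membered ring closure under non-basic conditions secures.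

Step 14
Reactants: 23 (1R,3E)-1-[(2R,3R)-2-[(1E)-3-acetoxy-2-methylprop-1-en-1-yl]-4-methylidene-5-oxooxolan-3-yl]-5-[(tert-butyldiphenylsilyl)oxy]-3-methylpent-3-en-1-yl 2-methylprop-2-enoate
Product: 24 (1R,3E)-1-[(2R,3R)-2-[(1E)-3-acetoxy-2-methylprop-1-en-1-yl]-4-methylidene-5-oxooxolan-3-yl]-5-hydroxy-3-methylpent-3-en-1-yl 2-methylprop-2-enoate (CNP0323189.1)
Conditions: HF·pyridine, pyridine, THF, 0 °C → rt
Reagents that add atoms: none
Why: Desilylation of the primary TBDPS ether with mildly acidic HF·pyridine should leave the acetate, the methacrylate and the α-methylene lactone untouched and changes no stereocentre.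

Compound list
1 | tert-butyl(but-3-yn-1-yloxy)dimethylsilane | C#CCCO[Si](C)(C)C(C)(C)C | starting material
2 | (E)-{4-[(tert-butyldimethylsilyl)oxy]-2-methylbut-1-en-1-yl}dimethylalane | C[Al](C)/C=C(\C)CCO[Si](C)(C)C(C)(C)C | intermediate
3 | lithium (E)-butyl{4-[(tert-butyldimethylsilyl)oxy]-2-methylbut-1-en-1-yl}dimethylaluminate | [Li+].CCCC[Al-](C)(C)/C=C(\C)CCO[Si](C)(C)C(C)(C)C | intermediate
4 | (2E)-5-[(tert-butyldimethylsilyl)oxy]-3-methylpent-2-en-1-ol | OC/C=C(\C)CCO[Si](C)(C)C(C)(C)C | intermediate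
5 | (3E)-1-[(tert-butyldimethylsilyl)oxy]-5-[(tert-butyldiphenylsilyl)oxy]-3-methylpent-3-ene | CC(C)(C)[Si](C)(C)OCC/C(C)=C/CO[Si](c1ccccc1)(c1ccccc1)C(C)(C)C | intermediate
6 | (3E)-5-[(tert-butyldiphenylsilyl)oxy]-3-methylpent-3-en-1-ol | OCC/C(C)=C/CO[Si](c1ccccc1)(c1ccccc1)C(C)(C)C | intermediate
7 | (3E)-5-[(tert-butyldiphenylsilyl)oxy]-3-methylpent-3-enal | O=CC/C(C)=C/CO[Si](c1ccccc1)(c1ccccc1)C(C)(C)C | intermediate
8 | methyl acrylate | C=CC(=O)OC | starting material
9 | [(tert-butyldimethylsilyl)oxy]acetaldehyde | O=CCO[Si](C)(C)C(C)(C)C | starting material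
10 | methyl 4-[(tert-butyldimethylsilyl)oxy]-3-hydroxy-2-methylidenebutanoate (racemic) | C=C(C(=O)OC)C(O)CO[Si](C)(C)C(C)(C)C | intermediate
11 | methyl (2Z)-2-(bromomethyl)-4-[(tert-butyldimethylsilyl)oxy]but-2-enoate | BrC/C(C(=O)OC)=C\CO[Si](C)(C)C(C)(C)C | intermediate
12 | (Z)-{4-[(tert-butyldimethylsilyl)oxy]-2-(methoxycarbonyl)but-2-en-1-yl}chromium(III) dichloride (chiral ligand on chromium not drawn) | Cl[Cr](Cl)C/C(C(=O)OC)=C\CO[Si](C)(C)C(C)(C)C | intermediate
13 | methyl (3S,4R,6E)-3-{[(tert-butyldimethylsilyl)oxy]methyl}-8-[(tert-butyldiphenylsilyl)oxy]-4-hydroxy-6-methyl-2-methylideneoct-6-enoate | O[C@H](C/C(C)=C/CO[Si](c1ccccc1)(c1ccccc1)C(C)(C)C)[C@@H](C(=C)C(=O)OC)CO[Si](C)(C)C(C)(C)C | intermediate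
14 | methyl (3S,4R,6E)-3-{[(tert-butyldimethylsilyl)oxy]methyl}-8-[(tert-butyldiphenylsilyl)oxy]-6-methyl-2-methylidene-4-[(2-methylprop-2-enoyl)oxy]oct-6-enoate | C=C(C)C(=O)O[C@H](C/C(C)=C/CO[Si](c1ccccc1)(c1ccccc1)C(C)(C)C)[C@@H](C(=C)C(=O)OC)CO[Si](C)(C)C(C)(C)C | intermediate
15 | methyl (3S,4R,6E)-8-[(tert-butyldiphenylsilyl)oxy]-3-(hydroxymethyl)-6-methyl-2-methylidene-4-[(2-methylprop-2-enoyl)oxy]oct-6-enoate | C=C(C)C(=O)O[C@H](C/C(C)=C/CO[Si](c1ccccc1)(c1ccccc1)C(C)(C)C)[C@@H](C(=C)C(=O)OC)CO | intermediate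
16 | methyl (3R,4R,6E)-8-[(tert-butyldiphenylsilyl)oxy]-3-formyl-6-methyl-2-methylidene-4-[(2-methylprop-2-enoyl)oxy]oct-6-enoate | C=C(C)C(=O)O[C@H](C/C(C)=C/CO[Si](c1ccccc1)(c1ccccc1)C(C)(C)C)[C@@H](C(=C)C(=O)OC)C=O | intermediate
17 | prop-2-yn-1-ol | C#CCO | starting material
18 | (E)-{3-[(dimethylalumanyl)oxy]-2-methylprop-1-en-1-yl}dimethylalane | C[Al](C)OC/C(C)=C/[Al](C)C | intermediate
19 | (2E)-3-iodo-2-methylprop-2-en-1-ol | OC/C(C)=C/I | intermediate
20 | (2E)-3-iodo-2-methylprop-2-en-1-yl acetate | CC(=O)OC/C(C)=C/I | intermediate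
21 | (E)-(3-acetoxy-2-methylprop-1-en-1-yl)chromium(III) dichloride | CC(=O)OC/C(C)=C/[Cr](Cl)Cl | intermediate
22 | methyl (3S,4R,6E)-3-[(1R,2E)-4-acetoxy-1-hydroxy-3-methylbut-2-en-1-yl]-8-[(tert-butyldiphenylsilyl)oxy]-6-methyl-2-methylidene-4-[(2-methylprop-2-enoyl)oxy]oct-6-enoate | C=C(C)C(=O)O[C@H](C/C(C)=C/CO[Si](c1ccccc1)(c1ccccc1)C(C)(C)C)[C@@H](C(=C)C(=O)OC)[C@H](O)/C=C(\C)COC(C)=O | intermediate
23 | (1R,3E)-1-[(2R,3R)-2-[(1E)-3-acetoxy-2-methylprop-1-en-1-yl]-4-methylidene-5-oxooxolan-3-yl]-5-[(tert-butyldiphenylsilyl)oxy]-3-methylpent-3-en-1-yl 2-methylprop-2-enoate | C=C(C)C(=O)O[C@H](C/C(C)=C/CO[Si](c1ccccc1)(c1ccccc1)C(C)(C)C)[C@H]1C(=C)C(=O)O[C@@H]1/C=C(\C)COC(C)=O | intermediate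
24 | (1R,3E)-1-[(2R,3R)-2-[(1E)-3-acetoxy-2-methylprop-1-en-1-yl]-4-methylidene-5-oxooxolan-3-yl]-5-hydroxy-3-methylpent-3-en-1-yl 2-methylprop-2-enoate | C=C(C)C(=O)O[C@H](C/C(C)=C/CO)[C@H]1C(=C)C(=O)O[C@@H]1/C=C(\C)COC(C)=O | target

Total step count: 14. Longest linear sequence: 10 steps (steps 1–4, 7–10, 13, 14).

Steps most likely to fail

Step 13. The alkenylchromium reagent may add to both faces of the aldehyde if the acrylate unit and the acyloxyalkyl arm compete for the anti position in the Felkin–Anh transition state. That would erode the configuration at the new carbinol carbon and lead to the cis-lactone alongside 23. The fallback sets out from 22 and comes back at 22. The coupling would be worked up without the acid treatment, so that 22 and its carbinol epimer stay open. Dess–Martin oxidation of the mixture would give the enone methyl (3R,4R,6E)-3-[(2E)-4-acetoxy-3-methylbut-2-enoyl]-8-[(tert-butyldiphenylsilyl)oxy]-6-methyl-2-methylidene-4-[(2-methylprop-2-enoyl)oxy]oct-6-enoate F1, in which that carbon is no longer stereogenic. A Corey–Bakshi–Shibata reduction (oxazaborolidine enantiomer chosen to deliver hydride to the Si face of the ketone, catecholborane, toluene, −78 °C) should then return 22 as a single epimer under reagent control, and 22 is lactonised to 23 with PPTS as in the route.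

Step 10. During oxidation and handling, the α-hydrogen of the product, which is activated by both the aldehyde and the acrylate, can be removed. This would lead to migration of the methylidene double bond into conjugation, epimerisation, or β-elimination of methacrylic acid. The fallback sets out from 13 and comes back at 23; it carries the secondary oxygen as a silyl ether, which is a far poorer leaving group, and installs the methacrylate after the ring is closed.
- Silylation of 13 (TBSOTf, 2,6-lutidine, CH2Cl2, −78 °C) would give the bis-TBS ether F2.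
- Buffered HF·pyridine would remove only the primary TBS group to give the primary alcohol F3.
- Dess–Martin oxidation would give the β-silyloxy aldehyde F4.
- Nozaki–Hiyama–Kishi coupling with 20 would give the open hydroxy ester F5, which PPTS would close to the silyl-protected lactone F6.
- Aqueous HF in MeCN would cleave the secondary TBS ether in the presence of the primary TBDPS ether to give the hydroxy lactone F7.
- Methacrylic anhydride, Et3N and DMAP would convert F7 into 23.

Step 7. The allylchromium species may equilibrate between its two alkene geometries or react through an open transition state, so that syn/anti and enantioface control fall short. The amine base may also move the double bond of aldehyde 7 into conjugation. The fallback sets out from 11 and comes back at 13. Palladium-catalysed borylation of 11 (B2pin2, Pd2(dba)3, DMSO, 50 °C) would give the allylboronate F8, isolated with CH2B and CH2OTBS cis. A chiral phosphoric acid-catalysed allylboration of 7 (TRIP-type catalyst, enantiomer chosen for Si-face attack, toluene, −30 °C) then runs through a closed chair transition state that is stereospecific for the syn adduct and needs no base, and should give 13 after work-up.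

Further compounds
F1 | step 13 | methyl (3R,4R,6E)-3-[(2E)-4-acetoxy-3-methylbut-2-enoyl]-8-[(tert-butyldiphenylsilyl)oxy]-6-methyl-2-methylidene-4-[(2-methylprop-2-enoyl)oxy]oct-6-enoate | C=C(C)C(=O)O[C@H](C/C(C)=C/CO[Si](c1ccccc1)(c1ccccc1)C(C)(C)C)[C@@H](C(=C)C(=O)OC)C(=O)/C=C(\C)COC(C)=O
F2 | step 10 | methyl (3S,4R,6E)-4-[(tert-butyldimethylsilyl)oxy]-3-{[(tert-butyldimethylsilyl)oxy]methyl}-8-[(tert-butyldiphenylsilyl)oxy]-6-methyl-2-methylideneoct-6-enoate | CC(C)(C)[Si](C)(C)O[C@H](C/C(C)=C/CO[Si](c1ccccc1)(c1ccccc1)C(C)(C)C)[C@@H](C(=C)C(=O)OC)CO[Si](C)(C)C(C)(C)C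
F3 | step 10 | methyl (3S,4R,6E)-4-[(tert-butyldimethylsilyl)oxy]-8-[(tert-butyldiphenylsilyl)oxy]-3-(hydroxymethyl)-6-methyl-2-methylideneoct-6-enoate | CC(C)(C)[Si](C)(C)O[C@H](C/C(C)=C/CO[Si](c1ccccc1)(c1ccccc1)C(C)(C)C)[C@@H](C(=C)C(=O)OC)CO
F4 | step 10 | methyl (3R,4R,6E)-4-[(tert-butyldimethylsilyl)oxy]-8-[(tert-butyldiphenylsilyl)oxy]-3-formyl-6-methyl-2-methylideneoct-6-enoate | CC(C)(C)[Si](C)(C)O[C@H](C/C(C)=C/CO[Si](c1ccccc1)(c1ccccc1)C(C)(C)C)[C@@H](C(=C)C(=O)OC)C=O
F5 | step 10 | methyl (3S,4R,6E)-3-[(1R,2E)-4-acetoxy-1-hydroxy-3-methylbut-2-en-1-yl]-4-[(tert-butyldimethylsilyl)oxy]-8-[(tert-butyldiphenylsilyl)oxy]-6-methyl-2-methylideneoct-6-enoate | CC(C)(C)[Si](C)(C)O[C@H](C/C(C)=C/CO[Si](c1ccccc1)(c1ccccc1)C(C)(C)C)[C@@H](C(=C)C(=O)OC)[C@H](O)/C=C(\C)COC(C)=O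
F6 | step 10 | (2E)-3-[(2R,3S)-3-{(1R,3E)-1-[(tert-butyldimethylsilyl)oxy]-5-[(tert-butyldiphenylsilyl)oxy]-3-methylpent-3-en-1-yl}-4-methylidene-5-oxooxolan-2-yl]-2-methylprop-2-en-1-yl acetate | CC(C)(C)[Si](C)(C)O[C@H](C/C(C)=C/CO[Si](c1ccccc1)(c1ccccc1)C(C)(C)C)[C@H]1C(=C)C(=O)O[C@@H]1/C=C(\C)COC(C)=O
F7 | step 10 | (2E)-3-[(2R,3R)-3-{(1R,3E)-5-[(tert-butyldiphenylsilyl)oxy]-1-hydroxy-3-methylpent-3-en-1-yl}-4-methylidene-5-oxooxolan-2-yl]-2-methylprop-2-en-1-yl acetate | O[C@H](C/C(C)=C/CO[Si](c1ccccc1)(c1ccccc1)C(C)(C)C)[C@H]1C(=C)C(=O)O[C@@H]1/C=C(\C)COC(C)=O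
F8 | step 7 | methyl (2E)-4-[(tert-butyldimethylsilyl)oxy]-2-[(4,4,5,5-tetramethyl-1,3,2-dioxaborolan-2-yl)methyl]but-2-enoate | CC1(C)OB(C/C(C(=O)OC)=C\CO[Si](C)(C)C(C)(C)C)OC1(C)C
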